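**Retrosynthetic overview**

1. Target ⇐ exo-face enolate hydroxylation at C16 and Fleming–Tamao unmasking of the C6 alcohol from a CH2SiMe2Ph group.
2. Ring D (last ring) ⇐ 5-exo closure of the C13–C16 bond by an α-keto radical generated from an α-iodo ethyl ketone (enolonium-type precursor) onto the ring-C alkene.
3. Ring C ⇐ Diels–Alder of butadiene with an α-acyl unsaturated spirolactone (C9–C11 and C8–C14), on the face anti to C5.
4. Spirolactone ⇐ alkoxide–enolate dianion at C10 plus an ethoxymethylidene β-keto ester (C9–C10, then O–C7 lactonisation).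
5. Ring A, key bond C5–C6 ⇐ enantioselective copper-catalysed conjugate addition of a silylmethyl Grignard reagent (hydroxymethyl anion equivalent) to 4,4-dimethylcyclohexadienone, with the enolate trapped by formaldehyde; ring order A → lactone → C → D.

Assumption: positions are given in kaurane numbering (ring A = C1–C5/C10, C6 = CH2OH carbon, lactone C20–O–C7, ring C = C8/C9/C11–C14, ring D = C8/C13–C16, C17 = methyl on C16), and the phosphoramidite enantiomer used in step 1 is the one that delivers the 5S adduct.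

**Step 1**
Reactants: 1 4,4-dimethylcyclohexa-2,5-dien-1-one; 2 (chloromethyl)dimethyl(phenyl)silane; 3 formaldehyde (monomer, cracked from paraformaldehyde)
Product: 6 (5S,6R)-5-{[dimethyl(phenyl)silyl]methyl}-6-(hydroxymethyl)-4,4-dimethylcyclohex-2-en-1-one, via Grignard reagent 4 (not isolated), via magnesium enolate 5 (not isolated)
Conditions: 2, Mg, Et2O, rt; then 1, CuBr·SMe2 (5 mol %), O,O′-(1,1′-binaphthyl-2,2′-diyl)-N,N-bis(1-phenylethyl)phosphoramidite (6 mol %; the diastereomer whose two 1-phenylethyl centres share one descriptor, opposite to that of the binaphthyl axis; enantiomer chosen for the 5S configuration), Et2O, −78 °C; then 3 (THF solution), −78 °C; aq. NH4Cl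
Reagents that add atoms: none
Why: Proposed new method: the silylmethyl Grignard reagent makes the formaldehyde-level carbon C6 nucleophilic and joins it to the electrophilic enone β-carbon C5, as in known racemic copper-catalysed silylmethyl Grignard conjugate additions; the chiral copper–phosphoramidite catalyst should select one enantiotopic alkene face as in known copper-catalysed desymmetrising conjugate additions of alkylmetals to 4,4-disubstituted cyclohexadienones (sets C5), and the magnesium enolate then adds to formaldehyde (aldol) anti to the new C5 substituent (trans; this C10 centre is reset in step 3).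

**Step 2**
Reactants: 7 ethyl 3-oxopentanoate; 8 triethyl orthoformate
Product: 9 ethyl 2-(ethoxymethylidene)-3-oxopentanoate (E/Z mixture)
Conditions: Ac2O (2.2 equiv), 130 °C, volatiles distilled off
Reagents that add atoms: none
Why: Standard orthoformate condensation (ethoxymethylenation) of an active methylene compound, driven by acetylation of the released ethanol; no stereocentre is formed.

**Step 3**
Reactants: 6 (5S,6R)-5-{[dimethyl(phenyl)silyl]methyl}-6-(hydroxymethyl)-4,4-dimethylcyclohex-2-en-1-one; 9 ethyl 2-(ethoxymethylidene)-3-oxopentanoate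
Product: 11 (6S,11R)-11-{[dimethyl(phenyl)silyl]methyl}-10,10-dimethyl-4-propanoyl-2-oxaspiro[5.5]undeca-4,8-diene-3,7-dione, via dilithium dianion 10 (not isolated)
Conditions: LiN(iPr)2 (2.2 equiv), THF, −78 → −40 °C; then 9, −78 → 0 °C; AcOH
Reagents that add atoms: none
Why: The alkoxide–enolate dianion (Fráter–Seebach type, protected against retro-aldol and β-elimination) undergoes Michael addition–elimination at the ethoxymethylidene carbon on the enolate face anti to the C5 silylmethyl group, which sets the quaternary C10 with C9 trans and C20 cis to C6, and the C20 alkoxide then lactonises onto the ethyl ester.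

**Step 4**
Reactants: 11 (6S,11R)-11-{[dimethyl(phenyl)silyl]methyl}-10,10-dimethyl-4-propanoyl-2-oxaspiro[5.5]undeca-4,8-diene-3,7-dione; 12 buta-1,3-diene
Product: 13 (5R,8S,9S,10S)-6-[dimethyl(phenyl)silyl]-1,15-dioxo-6,7:13,16-disecokaura-2,12-dien-7,20-olide
Conditions: 12 (excess), Sc(OTf)3 (10 mol %), CH2Cl2, −20 °C → rt, sealed vessel
Reagents that add atoms: none
Why: Lewis-acid-catalysed Diels–Alder reaction of a chelating, doubly activated dienophile; suprafacial addition gives the cis ring fusion (C8 and C9 together), and the diene approaches the alkene face flanked by the flat C1 carbonyl, anti to the bulkier C5 branch of the spiro centre.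

**Step 5**
Reactants: 13 (5R,8S,9S,10S)-6-[dimethyl(phenyl)silyl]-1,15-dioxo-6,7:13,16-disecokaura-2,12-dien-7,20-olide
Product: 15 (5R,8S,9S,10S,13R)-6-[dimethyl(phenyl)silyl]-1,15-dioxo-6,7-secokaur-2-en-7,20-olide (C16 epimer mixture), via alpha-iodo ketone 14 (not isolated)
Conditions: LiN(SiMe3)2 (1.05 equiv), THF, −78 °C; I2 (1.0 equiv), −78 °C; then Bu3SnH (1.2 equiv, slow addition), Et3B (20 mol %), air, THF/PhH, 0 °C → rt
Reagents that add atoms: none
Why: Iodination of the only possible ketone enolate gives an enolonium-type α-iodo ketone whose electrophilic C16 radical adds 5-exo-trig to C13 of the ring-C alkene (radical cyclisation joining two normally nucleophilic carbons); the acyl tether on C8 forces the new C13–C16 bond cis to C15 (sets C13), and the C12 radical is reduced by the stannane.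

**Step 6**
Reactants: 15 (5R,8S,9S,10S,13R)-6-[dimethyl(phenyl)silyl]-1,15-dioxo-6,7-secokaur-2-en-7,20-olide (C16 epimer mixture)
Product: 16 (5R,8S,9S,10S,13R)-6-hydroxy-1,15-dioxo-6,7-secokaur-2-en-7,20-olide (C16 epimer mixture)
Conditions: Hg(OAc)2 (1.5 equiv), AcOOH (32 % in AcOH), AcOH, rt
Reagents that add atoms: peracetic acid, CC(=O)OO
Why: Fleming–Tamao oxidation: mercuridesilylation removes the phenyl group and the peracid induces the silicon-to-oxygen shift of the primary C6 carbon; no stereocentre is touched, and the electron-poor enone, hindered ketone and lactone tolerate peracid at room temperature.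

**Step 7**
Reactants: 16 (5R,8S,9S,10S,13R)-6-hydroxy-1,15-dioxo-6,7-secokaur-2-en-7,20-olide (C16 epimer mixture)
Product: 17 (5R,8S,9S,10S,13R,16S)-6,16-dihydroxy-1,15-dioxo-6,7-secokaur-2-en-7,20-olide (target CNP0530135.1)
Conditions: KN(SiMe3)2 (2.3 equiv), THF, −78 °C; trans-2-(phenylsulfonyl)-3-phenyloxaziridine (1.3 equiv), −78 °C; AcOH
Reagents that add atoms: trans-2-(phenylsulfonyl)-3-phenyloxaziridine, O=S(=O)(N1OC1c1ccccc1)c1ccccc1
Why: Davis enolate hydroxylation: C16 is the only enolisable position (C8 and C10 are quaternary, the ring-A ketone has no α-hydrogen), both C16 epimers converge on one enolate, and the oxidant approaches the exo face away from the C9–C11–C12 bridge and ring A, giving exo OH and endo methyl (16S).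

**Compound list**

1 | 4,4-dimethylcyclohexa-2,5-dien-1-one | CC1(C)C=CC(=O)C=C1 | starting material
2 | (chloromethyl)dimethyl(phenyl)silane | ClC[Si](C)(C)c1ccccc1 | starting material
3 | formaldehyde (from paraformaldehyde) | C=O | starting material
4 | {[dimethyl(phenyl)silyl]methyl}magnesium chloride | C[Si](C)(C[Mg]Cl)c1ccccc1 | intermediate
5 | chloromagnesium dienolate of (5S)-5-{[dimethyl(phenyl)silyl]methyl}-4,4-dimethylcyclohex-2-en-1-one | CC1(C)C=CC(O[Mg]Cl)=C[C@@H]1C[Si](C)(C)c1ccccc1 | intermediate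
6 | (5S,6R)-5-{[dimethyl(phenyl)silyl]methyl}-6-(hydroxymethyl)-4,4-dimethylcyclohex-2-en-1-one | CC1(C)C=CC(=O)[C@@H](CO)[C@@H]1C[Si](C)(C)c1ccccc1 | intermediate
7 | ethyl 3-oxopentanoate | CCC(=O)CC(=O)OCC | starting material
8 | triethyl orthoformate | CCOC(OCC)OCC | starting material
9 | ethyl 2-(ethoxymethylidene)-3-oxopentanoate | CCOC=C(C(=O)CC)C(=O)OCC | intermediate
10 | dilithium alkoxide–dienolate of 6 | CC1(C)C=CC(O[Li])=C(CO[Li])[C@@H]1C[Si](C)(C)c1ccccc1 | intermediate
11 | (6S,11R)-11-{[dimethyl(phenyl)silyl]methyl}-10,10-dimethyl-4-propanoyl-2-oxaspiro[5.5]undeca-4,8-diene-3,7-dione | CC1(C)C=CC(=O)[C@]2(COC(=O)C(C(=O)CC)=C2)[C@@H]1C[Si](C)(C)c1ccccc1 | intermediate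
12 | buta-1,3-diene | C=CC=C | starting material
13 | (5R,8S,9S,10S)-6-[dimethyl(phenyl)silyl]-1,15-dioxo-6,7:13,16-disecokaura-2,12-dien-7,20-olide | CC1(C)C=CC(=O)[C@]2(COC(=O)[C@@]3(C(=O)CC)CC=CC[C@H]32)[C@@H]1C[Si](C)(C)c1ccccc1 | intermediate
14 | 16-iodo derivative of 13 (C16 epimers) | CC1(C)C=CC(=O)[C@]2(COC(=O)[C@@]3(C(=O)C(C)I)CC=CC[C@H]32)[C@@H]1C[Si](C)(C)c1ccccc1 | intermediate
15 | (5R,8S,9S,10S,13R)-6-[dimethyl(phenyl)silyl]-1,15-dioxo-6,7-secokaur-2-en-7,20-olide (C16 epimers) | CC1(C)C=CC(=O)[C@]2(COC(=O)[C@@]34C[C@@H](CC[C@H]32)C(C)C4=O)[C@@H]1C[Si](C)(C)c1ccccc1 | intermediate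
16 | (5R,8S,9S,10S,13R)-6-hydroxy-1,15-dioxo-6,7-secokaur-2-en-7,20-olide (C16 epimers) | CC1(C)C=CC(=O)[C@]2(COC(=O)[C@@]34C[C@@H](CC[C@H]32)C(C)C4=O)[C@@H]1CO | intermediate
17 | (5R,8S,9S,10S,13R,16S)-6,16-dihydroxy-1,15-dioxo-6,7-secokaur-2-en-7,20-olide | CC1(C)C=CC(=O)[C@]2(COC(=O)[C@@]34C[C@@H](CC[C@H]32)[C@](C)(O)C4=O)[C@@H]1CO | target

**Step count**

Total: 7 steps. Longest linear sequence: 6 steps (1, 3, 4, 5, 6, 7); step 2 is a one-step side branch.

**Three steps most likely to fail, each with a fallback**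

Step 1. Risks are slow transfer of the bulky silylmethyl group next to the quaternary C4 and an untested level of enantioselectivity. Fallback (racemic addition, then resolution): setting out from 1, an achiral CuI-catalysed addition of 4 with the same formaldehyde trapping gives 6 as a 1:1 mixture with its mirror image, (5R,6S)-5-{[dimethyl(phenyl)silyl]methyl}-6-(hydroxymethyl)-4,4-dimethylcyclohex-2-en-1-one F1. A lipase chosen by screening (for example Burkholderia cepacia lipase, vinyl acetate, t-BuOMe) acylates F1 to [(1S,6R)-6-{[dimethyl(phenyl)silyl]methyl}-5,5-dimethyl-2-oxocyclohex-3-en-1-yl]methyl acetate F2, and the unreacted alcohol is separated, which rejoins the route at 6.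

Step 3. Risks are formation of a quaternary centre flanked by C5 and C4, proton transfer to 9 instead of addition, and O- versus C-attack. Fallback (protect, add, then cyclise under acid): from 6, TBSCl/imidazole gives (5S,6R)-6-{[tert-butyl(dimethyl)silyl]oxymethyl}-5-{[dimethyl(phenyl)silyl]methyl}-4,4-dimethylcyclohex-2-en-1-one F3. Its mono-lithium enolate (LiN(iPr)2, 1.1 equiv, THF, −78 °C) adds to 9 with loss of ethoxide to give the acyclic alkylidene keto ester, ethyl 2-[(1-{[tert-butyl(dimethyl)silyl]oxymethyl}-6-{[dimethyl(phenyl)silyl]methyl}-5,5-dimethyl-2-oxocyclohex-3-en-1-yl)methylidene]-3-oxopentanoate F4 (C9 trans to the silylmethyl group). Aqueous HF in MeCN then removes the silyl ether, and the freed C20 alcohol lactonises, which rejoins the route at 11.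

Step 5. Risks are 6-endo closure to the bicyclo[2.2.2]octane, reduction of the radical before cyclisation, and the need to react through the conformer with the acyl group axial on ring C. Fallback (oxidative cycloalkenylation instead of a radical): from 13, TBSOTf/Et3N gives the silyl enol ether of the ethyl ketone, (5R,8S,9S,10S)-15-{[tert-butyl(dimethyl)silyl]oxy}-6-[dimethyl(phenyl)silyl]-1-oxo-6,7:13,16-disecokaura-2,12,15-trien-7,20-olide F5. Pd(OAc)2 in DMSO under O2 closes C13–C16 by enolate carbopalladation and β-hydride elimination to (5R,8S,9S,10S,13S)-6-[dimethyl(phenyl)silyl]-1,15-dioxo-6,7-secokaura-2,11-dien-7,20-olide F6. H2 with RhCl(PPh3)3 saturates the isolated C11=C12 alkene in preference to the hindered ring-A enone, which rejoins the route at 15.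

**Further compounds**

F1 | step 1 | (5R,6S)-5-{[dimethyl(phenyl)silyl]methyl}-6-(hydroxymethyl)-4,4-dimethylcyclohex-2-en-1-one | CC1(C)C=CC(=O)[C@H](CO)[C@H]1C[Si](C)(C)c1ccccc1
F2 | step 1 | [(1S,6R)-6-{[dimethyl(phenyl)silyl]methyl}-5,5-dimethyl-2-oxocyclohex-3-en-1-yl]methyl acetate | CC1(C)C=CC(=O)[C@H](COC(C)=O)[C@H]1C[Si](C)(C)c1ccccc1
F3 | step 3 | (5S,6R)-6-{[tert-butyl(dimethyl)silyl]oxymethyl}-5-{[dimethyl(phenyl)silyl]methyl}-4,4-dimethylcyclohex-2-en-1-one | CC1(C)C=CC(=O)[C@@H](CO[Si](C)(C)C(C)(C)C)[C@@H]1C[Si](C)(C)c1ccccc1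
F4 | step 3 | ethyl 2-[(1-{[tert-butyl(dimethyl)silyl]oxymethyl}-6-{[dimethyl(phenyl)silyl]methyl}-5,5-dimethyl-2-oxocyclohex-3-en-1-yl)methylidene]-3-oxopentanoate (C9 trans to the silylmethyl group) | CC1(C)C=CC(=O)[C@@](CO[Si](C)(C)C(C)(C)C)(C=C(C(=O)CC)C(=O)OCC)[C@@H]1C[Si](C)(C)c1ccccc1
F5 | step 5 | (5R,8S,9S,10S)-15-{[tert-butyl(dimethyl)silyl]oxy}-6-[dimethyl(phenyl)silyl]-1-oxo-6,7:13,16-disecokaura-2,12,15-trien-7,20-olide | CC1(C)C=CC(=O)[C@]2(COC(=O)[C@@]3(C(O[Si](C)(C)C(C)(C)C)=CC)CC=CC[C@H]32)[C@@H]1C[Si](C)(C)c1ccccc1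
F6 | step 5 | (5R,8S,9S,10S,13S)-6-[dimethyl(phenyl)silyl]-1,15-dioxo-6,7-secokaura-2,11-dien-7,20-olide (C16 epimers) | CC1(C)C=CC(=O)[C@]2(COC(=O)[C@@]34C[C@@H](C=C[C@H]32)C(C)C4=O)[C@@H]1C[Si](C)(C)c1ccccc1
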